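Compound numbers used throughout: 1 2,4,6-trihydroxybenzoic acid; 2 its benzyl ester; 3 the 4-O-methyl ether; 4 the mono-benzyl ether; 5 the aryl triflate; 6 allylboronic acid pinacol ester; 7 the allyl arene; 8 its ozonide; 9 the arylacetaldehyde; 10 acetyl bromide; 11 1-undecene; 12 the racemic 1-bromoalkyl acetate; 13 the protected (R)-acetate; 14 the target. Side-chain atoms are primed (C1′ benzylic, C2′ the stereocentre, C3′ the first carbon of the undecyl chain).

## Analysis of the target

Target 14 is an open-chain resorcylic acid: a single benzene ring bearing the carboxyl group at C1, a 2-acetoxytridecyl chain at C2, a methoxy group at C4 and a free hydroxyl at C6, with no other ring. Its only stereocentre is C2′ of the side chain, (R)-configured, a carbinol carbon flanked by the benzylic C1′ methylene and by the C3′ methylene of an unbranched undecyl chain, so there is no second stereocentre to relate it to and its two carbon substituents differ only beyond the first atom. That makes the classical answer, enantioselective reduction of the corresponding ketone, unattractive, because a catalyst has little to tell the two methylene groups apart. The C2′ acetate is the most delicate group: it does not survive the hydroxide or alkoxide needed to open a hindered 2,6-disubstituted benzoate, and the oxygen it masks lies five atoms from the carboxyl carbon, so any intermediate with a free C2′ hydroxyl or alkoxide next to an ester closes to the six-membered lactone (a 3-undecyl-3,4-dihydroisocoumarin). The electron-rich salicylic acid is prone to decarboxylation under heat or strong acid and is best released last and under neutral conditions. On the arene, three oxygens of a phloroglucinol carboxylate have to be told apart: one becomes the methyl ether, one stays a phenol and the third must be replaced by the C1′ carbon. The real difficulty is therefore to create the C2′ stereocentre with the acetyl group already on its oxygen, without ever passing through the free carbinol. The strategy rests on reading C2′ as a former aldehyde carbon: its oxygen is the carbonyl oxygen of an arylacetaldehyde, the acetyl group arrives from an acyl bromide, and the C2′–C3′ bond is made to an unfunctionalised C11 chain supplied as a terminal olefin.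

## Retrosynthetic reasoning

**14 back to 13.** The last bonds cut are the two O–CH2Ph bonds, that of the carboxyl group and that of the C6 phenol. Both fall in one neutral hydrogenolysis, the only kind of unmasking that leaves the secondary acetate alone and never exposes a carboxyl derivative to a free C2′ oxygen. A hydrolytic end game was ruled out for that reason. The forward step only has to spare the C2′–O bond, which it should because that carbon is homobenzylic, not benzylic.

**13 back to 9, 10 and 11.** The stereocentre is disconnected twice, at the C2′–C3′ bond and at the O–acetyl bond. This returns aldehyde 9, acetyl bromide 10 and 1-undecene 11, with the racemic 1-bromoalkyl acetate 12 as the species that actually couples. Cutting C1′–C2′ instead would need a benzylic carbanion beside an ester and an enantiopure electrophile. Cutting aryl–C1′ would need an sp3 metal reagent with a β-oxygen leaving group, which eliminates. The chosen cut asks only for an aldehyde and an unfunctionalised olefin. The gain is that the acetate is not a protecting group put on afterwards: it turns the C–Br bond of 12 into a radical precursor and anchors the catalyst, so the carbinol is never free, and both enantiomers of 12 converge on one product. The forward reaction must give linear hydrometalation of 11 and enantioselective capture of the α-acetoxy radical, and must outrun β-elimination from 12.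

**9 back to 7.** Aldehyde 9 is enolisable toward the arene and sits ortho to an ester, so it should exist only briefly. It is traced back to allyl arene 7 by adding one carbon across C2′. Oxidative cleavage of the terminal C=C through ozonide 8 unveils it under neutral conditions just before use.

**7 back to 5 and 6.** The aryl–C1′ bond is cut to aryl triflate 5 and allylboronate 6. This converts a C–C bond on a crowded arene into a C–O bond, that is, into one of the three ring oxygens of 1. The ortho ester activates the triflate toward oxidative addition. The forward coupling must transfer the allyl group without moving the double bond into conjugation.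

**5 back to 1.** Triflate 5 comes from phenol 4 by O-sulfonylation, 4 from diol 3 by benzylation of one of two equivalent hydroxyls, 3 from triol 2 by methylation of the para hydroxyl, and 2 from acid 1 by O-benzylation of the carboxylate. The order follows intrinsic reactivity: the carboxylate first, then the only non-chelated and most acidic hydroxyl, then one of the two chelated ones. Benzyl is chosen for both the ester and the ether so that a single final step removes them.

## Alternatives that were turned down

**Alternative 1:** The benzene ring itself is disconnected, back to the linear diketo-dioxinone A2, 6-[(6R)-6-(tert-butyldimethylsilyloxy)-2,4-dioxoheptadecyl]-2,2-dimethyl-4H-1,3-dioxin-4-one, whose stereocentre is bought as (3R)-3-hydroxytetradecanoic acid A3. In the forward key step an amine base triggers aldol addition of the dioxinone α-carbon to the far ketone, and dehydration then gives the acetonide-masked resorcylate A1, 7-hydroxy-2,2-dimethyl-5-[(R)-2-(tert-butyldimethylsilyloxy)tridecyl]-4H-1,3-benzodioxin-4-one.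
- For: the configuration comes from the chiral pool and does not depend on a catalyst. The arene is formed with the acid and one ortho oxygen tied together and the para hydroxyl free, so methylation is unambiguous and no cross-coupling is needed.
- Against: A1 carries a silyl ether where the target has an acetate, and an acetonide where it has a free salicylic acid. Removing the silyl group frees the C2′ oxygen five atoms from an activated dioxinone carbonyl, which is the set-up for translactonisation to the dihydroisocoumarin. The acetonide opens only with nucleophiles that also cleave an acetate, so the end game would have to pass through a benzyl ester anyway. Building A2 from A3 takes several C-acylations of sensitive dicarbonyl anions in a linear sequence.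
- Comparison: Alternative 1 is stronger on stereochemical certainty and on differentiating the ring oxygens (no statistical step like 3 to 4). The chosen route offers instead an end game with no free carbinol, protecting groups that leave by hydrogenolysis, and a shorter, convergent sequence.

**Alternative 2:** The C2′–O bond is disconnected through lactone A4, (R)-6,8-dimethoxy-3-undecylisochroman-1-one, back to racemic ketone A5, 5,7-dimethoxy-2-undecylindan-1-one. In the forward key step a Baeyer–Villiger monooxygenase inserts oxygen between the carbonyl carbon and the undecyl-bearing α-carbon of A5 while the slow enantiomer racemises through its enol.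
- For: A5 is quickly made by classical indanone chemistry. The stereocentre is set with oxygen from air, with retention at the migrating carbon, and a dynamic resolution can in principle convert all the material.
- Against: A4 is the ring-closed form of what the target keeps open. Reaching 14 would need lactone hydrolysis, protection of the carboxylate, acetylation of the alcohol before it recloses, deprotection, and selective cleavage of the methyl ether peri to the carbonyl. In Baeyer–Villiger chemistry an electron-rich aryl group competes with a secondary alkyl group for migration, so the enzyme must control regio- and enantioselectivity on a substrate with a lipophilic C11 tail and a peri methoxy group. Racemisation of a 2-alkylindanone at enzyme-compatible pH is slow.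
- Comparison: Alternative 2 is stronger in step economy up to the stereocentre and in reagent cost. The chosen route maps onto the target better: 13 is one hydrogenolysis from 14 and the lactone is never formed.

**Alternative 3:** Two ring bonds of the arene (C1–C6 and C2–C3) are disconnected, to the chiral ynoate A7, benzyl (5R)-5-acetoxyhexadec-2-ynoate, and the diene A8, 1,3-dimethoxy-1-(trimethylsilyloxy)buta-1,3-diene. The forward key step is a thermal [4+2] cycloaddition followed by aromatisation to A6, benzyl 2-[(R)-2-acetoxytridecyl]-6-hydroxy-4-methoxybenzoate.
- For: the regiochemistry is electronically matched and the oxygen pattern arrives differentiated, with free 6-OH and 4-OMe. No phenol protecting group is needed, A6 is one hydrogenolysis from 14, and the acetate is in place before the ring exists.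
- Against: the key step does not make the stereocentre, which must be imported (for instance from a resolved terminal epoxide) and acetylated in a separate sequence leading to A7. β-Alkyl ynoates are sluggish dienophiles, and A8 is thermally and hydrolytically fragile at the temperatures they need. Aromatisation can expel either the alkoxy or the silyloxy group, which blurs the 6-OH/6-OMe outcome.
- Comparison: Alternative 3 is at least equal in length and better in protecting-group economy. The chosen route offers predictable arene chemistry on a preformed ring, and it creates the stereocentre catalytically from achiral feedstocks in the same step that installs the acetate.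

Key step: step 7

Assumption: the sense of induction of the bis(oxazoline) nickel catalyst cannot be read from the structure, so the ligand antipode giving (R)-13 is taken to be identified on a simple model aldehyde; a ligand of the type 2,2′-(propane-2,2-diyl)bis(4-phenyl-4,5-dihydrooxazole), available as both antipodes, is proposed. Acid 1 is used as its commercial monohydrate.

## Route

Step 1
Reactants: 1 2,4,6-trihydroxybenzoic acid
Product: 2 benzyl 2,4,6-trihydroxybenzoate
Conditions: BnBr (1.0 equiv), KHCO3 (1.1 equiv), DMF, rt → 40 °C
Reagents that add atoms: benzyl bromide, BrCc1ccccc1
Why: Carboxylate O-alkylation: bicarbonate deprotonates only the strongly acidic carboxyl group while the phenols stay protonated and hydrogen-bonded, and the carboxylate is benzylated by SN2 displacement; the mild temperature should keep 1 from decarboxylating.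

Step 2
Reactants: 2 benzyl 2,4,6-trihydroxybenzoate
Product: 3 benzyl 2,6-dihydroxy-4-methoxybenzoate
Conditions: MeOH (1.1 equiv), PPh3, DIAD, THF, 0 °C → rt
Reagents that add atoms: methanol, CO
Why: Mitsunobu etherification: the 4-OH is the most acidic hydroxyl and the only one not hydrogen-bonded to the ester, so it should be the one that protonates the betaine and is methylated, leaving the chelated 2- and 6-OH free.

Step 3
Reactants: 3 benzyl 2,6-dihydroxy-4-methoxybenzoate
Product: 4 benzyl 2-(benzyloxy)-6-hydroxy-4-methoxybenzoate
Conditions: BnBr (1.05 equiv), K2CO3 (1.1 equiv), acetone, 56 °C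
Reagents that add atoms: benzyl bromide, BrCc1ccccc1
Why: Williamson etherification: with one equivalent of base and halide one of the two equivalent hydroxyls is benzylated, and the remaining one, now in a strong hydrogen bond to the ester carbonyl, should react much more slowly, holding the reaction at the mono-ether.

Step 4
Reactants: 4 benzyl 2-(benzyloxy)-6-hydroxy-4-methoxybenzoate
Product: 5 benzyl 2-(benzyloxy)-4-methoxy-6-{[(trifluoromethyl)sulfonyl]oxy}benzoate
Conditions: Tf2O (1.2 equiv), pyridine, CH2Cl2, 0 °C
Reagents that add atoms: trifluoromethanesulfonic anhydride, O=S(=O)(OS(=O)(=O)C(F)(F)F)C(F)(F)F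
Why: O-Sulfonylation of a phenol: the chelated hydroxyl is the only nucleophile left, and the benzyl ester, benzyl ether and methyl ether are inert to Tf2O/pyridine.

Step 5
Reactants: 5 benzyl 2-(benzyloxy)-4-methoxy-6-{[(trifluoromethyl)sulfonyl]oxy}benzoate; 6 allylboronic acid pinacol ester
Product: 7 benzyl 2-allyl-6-(benzyloxy)-4-methoxybenzoate
Conditions: Pd(PPh3)4 (5 mol%), CsF (3 equiv), THF, 65 °C
Reagents that add atoms: none
Why: Suzuki–Miyaura coupling: zerovalent palladium inserts into the C–OTf bond, which the ortho ester activates, the fluoride-activated allylboronate transmetalates and reductive elimination gives the allyl arene; fluoride as base avoids saponification and should keep the terminal olefin from migrating.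

Step 6
Reactants: 7 benzyl 2-allyl-6-(benzyloxy)-4-methoxybenzoate
Product: 9 benzyl 2-(benzyloxy)-4-methoxy-6-(2-oxoethyl)benzoate, via secondary ozonide 8 (not isolated)
Conditions: O3, CH2Cl2, −78 °C (Sudan Red 7B end-point); then PPh3, −78 °C → rt
Reagents that add atoms: ozone, [O-][O+]=O
Why: Ozonolysis with reductive work-up: the isolated terminal alkene is far more reactive toward ozone than the ester-deactivated arene, the dye end-point prevents excess ozone, and PPh3 reduces ozonide 8 under neutral conditions so that 9 should neither enolise nor close onto the ester; 9 is used at once.

Step 7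
Reactants: 9 benzyl 2-(benzyloxy)-4-methoxy-6-(2-oxoethyl)benzoate; 10 acetyl bromide; 11 1-undecene
Product: 13 benzyl 2-[(2R)-2-acetoxytridecyl]-6-(benzyloxy)-4-methoxybenzoate, via racemic 1-bromoalkyl acetate 12 (not isolated)
Conditions: 10 (1.0 equiv), CH2Cl2, −20 → 0 °C; then 11 (1.5 equiv), NiBr2·DME (10 mol%), chiral bis(oxazoline) ligand (12 mol%), (EtO)3SiH (2.5 equiv), K3PO4·H2O (2.5 equiv), DMA/i-Pr2O, 0 °C → rt
Reagents that add atoms: none
Why: Acetyl bromide adds across the C=O of 9 to give racemic 12, and the nickel salt, ligand, silane and phosphate generate a ligated nickel hydride that inserts 11 in the anti-Markovnikov sense to a primary undecylnickel species. This species abstracts bromine from either enantiomer of 12, the planar α-acetoxyalkyl radical is captured at nickel, and reductive elimination from the trivalent dialkylnickel forms the C2′–C3′ bond, the monovalent nickel bromide being returned to the hydride by silane and base. The closest known reaction type is the nickel-hydride enantioconvergent hydroalkylation of terminal olefins with racemic 1-bromoalkyl esters, including its one-pot aldehyde, acyl bromide, olefin and hydrosilane form. No ring is closed. The C2′ stereocentre is set under catalyst control by the bis(oxazoline) on nickel at the radical-capture and reductive-elimination stage, with the acetate carbonyl serving as the second binding point, and the (R) sense is fixed by the choice of ligand antipode. The step needs linear regiochemistry, which the unhindered terminal olefin secures. It needs chemoselectivity for the C–Br bond over aryl–O, benzyl ester and benzyl ether bonds, none of which is activated toward nickel at room temperature. It also needs radical formation to outrun loss of HBr across C1′–C2′, which is helped by forming 12 cold with exactly one equivalent of 10 and adding it to the working catalyst.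

Step 8
Reactants: 13 benzyl 2-[(2R)-2-acetoxytridecyl]-6-(benzyloxy)-4-methoxybenzoate
Product: 14 2-[(2R)-2-acetoxytridecyl]-6-hydroxy-4-methoxybenzoic acid
Conditions: H2 (1 atm), 10% Pd/C, EtOAc, rt
Reagents that add atoms: none
Why: Catalytic hydrogenolysis cleaves both benzylic C–O bonds (ester and aryl ether); the C2′–OAc bond is homobenzylic and no acid or base is present, so the acetate should stay, the stereocentre is untouched and no lactone can form.

## Compound list

1 | 2,4,6-trihydroxybenzoic acid | OC(=O)c1c(O)cc(O)cc1O | starting material
2 | benzyl 2,4,6-trihydroxybenzoate | O=C(OCc1ccccc1)c1c(O)cc(O)cc1O | intermediate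
3 | benzyl 2,6-dihydroxy-4-methoxybenzoate | COc1cc(O)c(C(=O)OCc2ccccc2)c(O)c1 | intermediate
4 | benzyl 2-(benzyloxy)-6-hydroxy-4-methoxybenzoate | COc1cc(O)c(C(=O)OCc2ccccc2)c(OCc2ccccc2)c1 | intermediate
5 | benzyl 2-(benzyloxy)-4-methoxy-6-{[(trifluoromethyl)sulfonyl]oxy}benzoate | COc1cc(OCc2ccccc2)c(C(=O)OCc2ccccc2)c(OS(=O)(=O)C(F)(F)F)c1 | intermediate
6 | allylboronic acid pinacol ester (2-allyl-4,4,5,5-tetramethyl-1,3,2-dioxaborolane) | C=CCB1OC(C)(C)C(C)(C)O1 | starting material
7 | benzyl 2-allyl-6-(benzyloxy)-4-methoxybenzoate | C=CCc1cc(OC)cc(OCc2ccccc2)c1C(=O)OCc1ccccc1 | intermediate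
8 | benzyl 2-(benzyloxy)-4-methoxy-6-[(1,2,4-trioxolan-3-yl)methyl]benzoate (racemic secondary ozonide) | O=C(OCc1ccccc1)c1c(CC2OCOO2)cc(OC)cc1OCc1ccccc1 | intermediate
9 | benzyl 2-(benzyloxy)-4-methoxy-6-(2-oxoethyl)benzoate | O=CCc1cc(OC)cc(OCc2ccccc2)c1C(=O)OCc1ccccc1 | intermediate
10 | acetyl bromide | CC(=O)Br | starting material
11 | 1-undecene | C=CCCCCCCCCC | starting material
12 | benzyl 2-(2-acetoxy-2-bromoethyl)-6-(benzyloxy)-4-methoxybenzoate (racemic) | CC(=O)OC(Br)Cc1cc(OC)cc(OCc2ccccc2)c1C(=O)OCc1ccccc1 | intermediate
13 | benzyl 2-[(2R)-2-acetoxytridecyl]-6-(benzyloxy)-4-methoxybenzoate | CCCCCCCCCCC[C@H](Cc1cc(OC)cc(OCc2ccccc2)c1C(=O)OCc1ccccc1)OC(C)=O | intermediate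
14 | 2-[(2R)-2-acetoxytridecyl]-6-hydroxy-4-methoxybenzoic acid | CCCCCCCCCCC[C@H](Cc1cc(OC)cc(O)c1C(=O)O)OC(C)=O | target

## Step count and risk

Total: 8 steps. Longest linear sequence: 8 steps (1 to 14); 6, 10 and 11 enter directly as purchased.

**Step 7 (key step).** The most likely failure is loss of the 1-bromoalkyl acetate before it reaches nickel. One path is base-induced elimination of HBr across C1′–C2′ to the aryl-conjugated enol acetate, since the C1′ hydrogens are benzylic. Another is ionisation of the C–Br bond and capture of the acyloxycarbenium ion by the carbonyl oxygen of the ortho benzyl ester, which would close a six-membered ring and shed the benzyl group. Further risks are erosion of enantioselectivity, because acetyl is the smallest possible anchor and the benzyl ether and ester oxygens offer competing coordination, and plain reduction of the C–Br bond by the nickel hydride.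

Fallback, from 9 to 14 by reagent-controlled allylation and chain extension:
- Brown allylation of 9 with the B-allyldiisopinocampheylborane antipode that gives the (R)-carbinol (Et2O, −78 °C, ethanolamine work-up to avoid base-induced lactonisation) would give benzyl 2-(benzyloxy)-6-[(2R)-2-hydroxypent-4-en-1-yl]-4-methoxybenzoate F1.
- Immediate acetylation (Ac2O, pyridine, DMAP, 0 °C) would give benzyl 2-[(2R)-2-acetoxypent-4-en-1-yl]-6-(benzyloxy)-4-methoxybenzoate F2.
- Cross-metathesis with 1-decene (C=CCCCCCCCC; second-generation Grubbs catalyst, CH2Cl2, 40 °C) would give benzyl 2-[(2R)-2-acetoxytridec-4-en-1-yl]-6-(benzyloxy)-4-methoxybenzoate F3 as an E/Z mixture.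
- H2 over 10% Pd/C in EtOAc would then saturate the olefin and remove both benzyl groups in one operation, rejoining the route at 14.

**Step 1.** The phloroglucinol nucleus may be benzylated at O-4 or at ring carbon alongside the carboxylate, and 1 may decarboxylate if the alkylation has to be warmed, because the doubly chelated carboxylate is a poor nucleophile.

Fallback, from 1 to 4, replacing steps 1 to 3 together and also removing the selectivity questions of steps 2 and 3:
- Acetone with TFAA/TFA would tie up the acid and one ortho hydroxyl as 5,7-dihydroxy-2,2-dimethyl-4H-1,3-benzodioxin-4-one F4.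
- Mitsunobu methylation (MeOH, PPh3, DIAD) of the only non-chelated hydroxyl would give 5-hydroxy-7-methoxy-2,2-dimethyl-4H-1,3-benzodioxin-4-one F5.
- Benzylation (BnBr, K2CO3, DMF, 60 °C) would give 5-(benzyloxy)-7-methoxy-2,2-dimethyl-4H-1,3-benzodioxin-4-one F6.
- Opening of the dioxinone with sodium benzyloxide (BnOH, NaH, THF, 0 °C → rt), with loss of acetone, would deliver 4 directly.

**Step 3.** Over-alkylation to the bis-benzyl ether or stalled conversion may occur, because the two hydroxyls are equivalent and discrimination rests only on deactivation after the first alkylation.

Fallback, from 3 to 7, with the order of operations reversed: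
- Mono-triflation (Tf2O 1.0 equiv, pyridine, CH2Cl2, −20 °C), in which the first triflate deactivates the second hydroxyl electronically, would give benzyl 2-hydroxy-4-methoxy-6-{[(trifluoromethyl)sulfonyl]oxy}benzoate F7.
- Suzuki–Miyaura allylation with 6 under the conditions of step 5 would give benzyl 2-allyl-6-hydroxy-4-methoxybenzoate F8.
- Benzylation of its single hydroxyl (BnBr, K2CO3, acetone) would rejoin the route at 7.

**Step 6.** Ozone may over-oxidise the dialkoxyarene or the benzylic ether positions, and the arylacetaldehyde may degrade by enolisation and ring closure onto the ester during purification.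

Fallback, from 7 to 9 in two stages without ozone:
- Upjohn dihydroxylation (OsO4 cat., N-methylmorpholine N-oxide, acetone/H2O) would give the racemic diol benzyl 2-(benzyloxy)-6-(2,3-dihydroxypropyl)-4-methoxybenzoate F9.
- Glycol cleavage with NaIO4 (THF/H2O, rt) would release 9 under neutral conditions.

## Further compounds

F1 | step 7 | benzyl 2-(benzyloxy)-6-[(2R)-2-hydroxypent-4-en-1-yl]-4-methoxybenzoate | C=CC[C@H](Cc1cc(OC)cc(OCc2ccccc2)c1C(=O)OCc1ccccc1)O
F2 | step 7 | benzyl 2-[(2R)-2-acetoxypent-4-en-1-yl]-6-(benzyloxy)-4-methoxybenzoate | C=CC[C@H](Cc1cc(OC)cc(OCc2ccccc2)c1C(=O)OCc1ccccc1)OC(C)=O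
F3 | step 7 | benzyl 2-[(2R)-2-acetoxytridec-4-en-1-yl]-6-(benzyloxy)-4-methoxybenzoate (E/Z mixture) | CCCCCCCCC=CC[C@H](Cc1cc(OC)cc(OCc2ccccc2)c1C(=O)OCc1ccccc1)OC(C)=O
F4 | step 1 | 5,7-dihydroxy-2,2-dimethyl-4H-1,3-benzodioxin-4-one | CC1(C)OC(=O)c2c(O)cc(O)cc2O1
F5 | step 1 | 5-hydroxy-7-methoxy-2,2-dimethyl-4H-1,3-benzodioxin-4-one | COc1cc(O)c2C(=O)OC(C)(C)Oc2c1
F6 | step 1 | 5-(benzyloxy)-7-methoxy-2,2-dimethyl-4H-1,3-benzodioxin-4-one | COc1cc(OCc2ccccc2)c2C(=O)OC(C)(C)Oc2c1
F7 | step 3 | benzyl 2-hydroxy-4-methoxy-6-{[(trifluoromethyl)sulfonyl]oxy}benzoate | COc1cc(O)c(C(=O)OCc2ccccc2)c(OS(=O)(=O)C(F)(F)F)c1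
F8 | step 3 | benzyl 2-allyl-6-hydroxy-4-methoxybenzoate | C=CCc1cc(OC)cc(O)c1C(=O)OCc1ccccc1
F9 | step 6 | benzyl 2-(benzyloxy)-6-(2,3-dihydroxypropyl)-4-methoxybenzoate (racemic) | OCC(O)Cc1cc(OC)cc(OCc2ccccc2)c1C(=O)OCc1ccccc1
A1 | alternative 1 | 7-hydroxy-2,2-dimethyl-5-[(R)-2-(tert-butyldimethylsilyloxy)tridecyl]-4H-1,3-benzodioxin-4-one | CCCCCCCCCCC[C@H](Cc1cc(O)cc2OC(C)(C)OC(=O)c12)O[Si](C)(C)C(C)(C)C
A2 | alternative 1 | 6-[(6R)-6-(tert-butyldimethylsilyloxy)-2,4-dioxoheptadecyl]-2,2-dimethyl-4H-1,3-dioxin-4-one | CCCCCCCCCCC[C@H](CC(=O)CC(=O)CC1=CC(=O)OC(C)(C)O1)O[Si](C)(C)C(C)(C)C
A3 | alternative 1 | (3R)-3-hydroxytetradecanoic acid | CCCCCCCCCCC[C@@H](O)CC(=O)O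
A4 | alternative 2 | (R)-6,8-dimethoxy-3-undecylisochroman-1-one | CCCCCCCCCCC[C@@H]1Cc2cc(OC)cc(OC)c2C(=O)O1
A5 | alternative 2 | 5,7-dimethoxy-2-undecylindan-1-one (racemic) | CCCCCCCCCCCC1Cc2cc(OC)cc(OC)c2C1=O
A6 | alternative 3 | benzyl 2-[(R)-2-acetoxytridecyl]-6-hydroxy-4-methoxybenzoate | CCCCCCCCCCC[C@H](Cc1cc(OC)cc(O)c1C(=O)OCc1ccccc1)OC(C)=O
A7 | alternative 3 | benzyl (5R)-5-acetoxyhexadec-2-ynoate | CCCCCCCCCCC[C@H](CC#CC(=O)OCc1ccccc1)OC(C)=O
A8 | alternative 3 | 1,3-dimethoxy-1-(trimethylsilyloxy)buta-1,3-diene | C=C(OC)C=C(OC)O[Si](C)(C)C
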